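- I counted the partner.

| setting | zeta | theta | flask |
|---|---|---|---|
| starting material | 0.80 M | 0.80 M | 0.80 M |
| coupling partner | 0.96 M | 0.96 M | 0.960 M |
| precatalyst | 1 mM | 2 mM | 1.0 mM |
| remark | the very flask that is asked about, followed so far | run made earlier |  |
| time |  |  | 50 min |

| run | time / min | starting material / % | product / % |
|---|---|---|---|
| zeta | 3.00 | 28.4 | 4.3 |
| zeta | 6.00 | 28.3 | 5.5 |
| zeta | 10.0 | 26.7 | 8.5 |
| zeta | 12.0 | 26.0 | 7.9 |
| zeta | 15.0 | 26.5 | 9.4 |
| theta | 3.00 | 27.3 | 7.8 |
| theta | 8.00 | 26.0 | 12.4 |
| theta | 15.0 | 24.3 | 13.7 |
| theta | 25.0 | 25.2 | 13.4 |
| theta | 40.0 | 24.6 | 15.3 |

(each reading ± 0.5 percentage points)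

- candidate steps: starting material + coupling partner + catalyst -> catalyst + product; coupling partner + precatalyst -> catalyst + spent reagent; 2 coupling partner -> homo dimer; starting material <-> dormant form
- the reaction counts as stopped when no species that holds the starting material changes by six tenths of a point or more over the second half of the time
- what has gone from starting material into another species counts as reacted, even if it can come back

1. at 50 min, what has stopped the reaction, if anything has (it is still moving / no working catalyst is left / all of the starting material has reacted / the coupling partner has run out first)
2. share of the starting material used up at 50 min
3. product at 50 min, in percent of the starting material charged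

- Zeta and theta had the same charges of starting material and coupling partner, but theta had twice the precatalyst.
- Theta's product rose by 1.6 percentage points from 15.0 min to 40.0 min, so it had nearly stopped.
- Its starting material still read 24.6%, so that had not run out. The candidate steps give the catalyst back at each turn, so I looked at the coupling partner.
- Each product takes one partner. At 15.0 min, zeta's product had taken 7.83% of the partner's charge. I call this share of the charge found in product the partner capture.
- At the same time, theta's capture was 11.4%. It was less than double zeta's.
- I read this as two paths competing for one charge. The product path uses catalyst and the homo dimer path does not. Theta, with more precatalyst, held the larger capture.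
- So I took the partner as the limiting reagent, although it was charged in excess. For the asked flask, which is zeta continued, I expected a stop with product near 9.4% and 73.5% of the starting material used up.
- The forecast gave no working catalyst is left, 74% and 11%, saying “the catalyst has most likely died”, and so differed from me on the cause.
- At 50 min, the asked flask gave 9.70% product and 73.4% used up. The outcome was: the coupling partner has run out first. Its partner stood at 0.028% of the charge, and its catalyst at 46.6% of the catalyst charged.

    starting material + coupling partner + catalyst → catalyst + product (k = 17.0 M⁻² s⁻¹)
    coupling partner + precatalyst → catalyst + spent reagent (k = 0.00800 M⁻¹ s⁻¹)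
    2 coupling partner → homo dimer (k = 0.0220 M⁻¹ s⁻¹)
    starting material ⇌ dormant form (K = 2.40, k = 0.150 s⁻¹)

- The asked flask's capture came to 8.08%, beside my 7.83% from the zeta reading, and its homo dimer held 91.8% of the partner's charge. A neighbouring flask took 4.00 mM of precatalyst, with the other charges and the time unchanged. Its product reached 20.5%, so its capture was 17.1%, which is 2.12 times the asked flask's 8.08%. Its homo dimer held 82.7% of the partner's charge. At 50.0 min, the neighbouring flask had 0% of its partner left and 36.8% of its catalyst charge standing as catalyst.

Readings and results were generated by integration from invented constants; the scatter is artificial.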